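**Plan**

1. The target is (2R)-5-formyl-δ-tocotrienol. The last bond cut is C5–CHO, by ortho-formylation of the chromanol.
2. The C6–OH group stands para to C8a–O1, so the chromanol is the aromatised form of a para-quinol ether. The dihydropyran ring (O1, C2, C3, C4, C4a, C8a) is therefore cut at C4–C4a and traced back to a five-membered oxolane (O1, C2, C3, C4, C8a) spiro-fused at C8a to a cyclohexa-2,5-dienone whose carbonyl is C6.
3. The spirodienone is cut at O1–C8a (oxidative ipso-cyclisation of a para-alkylphenol by its own tertiary alcohol). The phenol is cut at aryl–CH2 (B-alkyl Suzuki coupling of hydroborated (R)-geranyllinalool with 4-bromo-3-methylphenol).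
4. Forward order: chain with its stereocentre, then aryl–alkyl union, then the spiro oxolane, then ring expansion to the chroman, then the formyl group.
5. Stereochemistry: C2 comes from a Sharpless asymmetric epoxidation of geranylgeraniol with D-(−)-tartrate. The oxygen is transposed to the tertiary carbinol without breaking its C–O bond, and that bond is never broken later. The two E-alkenes come with geranylgeraniol.

Key step: step 8

Remark: the SMILES defines the (2R) centre and an all-E side chain (natural tocotrienol series); (2E,6E,10E)-geranylgeraniol and 4-bromo-3-methylphenol are taken as commercial.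

**Route**

Step 1
Reactants: 1 (2E,6E,10E)-geranylgeraniol
Product: 2 [(2R,3R)-3-methyl-3-[(3E,7E)-4,8,12-trimethyltrideca-3,7,11-trien-1-yl]oxiran-2-yl]methanol
Conditions: Ti(OiPr)4 (cat.), D-(−)-diethyl tartrate (cat.), t-BuOOH, 4 Å MS, CH2Cl2, −20 °C
Reagents that add atoms: tert-butyl hydroperoxide, CC(C)(C)OO
Why: Sharpless asymmetric epoxidation is hydroxyl-directed, so only the 2,3-alkene of the tetraene should react, and the D-(−)-tartrate ligand should give the (2R,3R)-epoxide, which fixes the configuration of the future C2.

Step 2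
Reactants: 2 (2R,3R)-2,3-epoxygeranylgeraniol
Product: 3 (2S,3R)-2-(iodomethyl)-3-methyl-3-[(3E,7E)-4,8,12-trimethyltrideca-3,7,11-trien-1-yl]oxirane
Conditions: PPh3, imidazole, I2, CH2Cl2, 0 °C
Reagents that add atoms: iodine, II
Why: Appel-type iodination of the primary alcohol under buffered, neutral conditions should leave the trisubstituted epoxide and the alkenes intact; no stereocentre is touched (the C2 descriptor changes only through CIP priority).

Step 3
Reactants: 3 epoxy iodide
Product: 4 (3R,6E,10E)-3,7,11,15-tetramethylhexadeca-1,6,10,14-tetraen-3-ol ((R)-geranyllinalool)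
Conditions: activated Zn dust, EtOH, 70 °C
Reagents that add atoms: none
Why: Zinc insertion into the C–I bond followed by β-elimination of the epoxide oxygen (reductive opening of a 2,3-epoxy halide) should give the vinyl carbinol, and because the C3–O bond is never broken the centre is retained as (R).

Step 4
Reactants: 5 4-bromo-3-methylphenol
Product: 6 tert-butyl(4-bromo-3-methylphenoxy)dimethylsilane
Conditions: TBSCl, imidazole, DMF, rt
Reagents that add atoms: tert-butyldimethylsilyl chloride (TBSCl), CC(C)(C)[Si](C)(C)Cl
Why: Standard silylation masks the phenol so that the aryl bromide behaves as an ordinary electrophile in the cross-coupling.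

Step 5
Reactants: 4 (R)-geranyllinalool; 6 tert-butyl(4-bromo-3-methylphenoxy)dimethylsilane
Product: 8 (3R,6E,10E)-1-[4-(tert-butyldimethylsilyloxy)-2-methylphenyl]-3,7,11,15-tetramethylhexadeca-6,10,14-trien-3-ol, via alkylborane 7 (not isolated)
Conditions: 9-BBN (1.5 equiv), THF, 0 °C → rt; then 6, Pd(OAc)2 (cat.), SPhos (cat.), K3PO4, THF/H2O, 60 °C
Reagents that add atoms: none
Why: 9-BBN should hydroborate the monosubstituted vinyl group anti-Markovnikov much faster than the trisubstituted alkenes, and the B-alkyl-9-BBN should then undergo B-alkyl Suzuki–Miyaura coupling with the aryl bromide, the carbinol centre being a spectator.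

Step 6
Reactants: 8 silyl ether
Product: 9 4-[(3R,6E,10E)-3-hydroxy-3,7,11,15-tetramethylhexadeca-6,10,14-trien-1-yl]-3-methylphenol
Conditions: Bu4NF, THF, 0 °C
Reagents that add atoms: none
Why: Fluoride cleavage of the aryl silyl ether should free the phenol without affecting the tertiary alcohol or the polyene.

Step 7
Reactants: 9 phenol carbinol
Product: 10 (2R)-2,6-dimethyl-2-[(3E,7E)-4,8,12-trimethyltrideca-3,7,11-trien-1-yl]-1-oxaspiro[4.5]deca-6,9-dien-8-one (both epimers at the spiro carbon)
Conditions: PhI(OAc)2, CF3CH2OH/CH2Cl2, −10 → 0 °C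
Reagents that add atoms: none
Why: Oxidative dearomatisation of a para-alkylphenol with the hypervalent iodine reagent should be followed by ipso attack of the tethered tertiary hydroxyl (5-exo spiroetherification), the phenol being oxidised much faster than the isolated alkenes; the new spiro centre is uncontrolled and is destroyed in step 8.

Step 8
Reactants: 10 spirodienone
Product: 11 (2R)-2,8-dimethyl-2-[(3E,7E)-4,8,12-trimethyltrideca-3,7,11-trien-1-yl]-3,4-dihydro-2H-chromen-6-ol ((R)-δ-tocotrienol)
Conditions: BF3·OEt2 (20 mol %), CH2Cl2, −40 → −10 °C; then Et3N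
Reagents that add atoms: none
Why: BF3 should bind the dienone carbonyl (the future C6–O) to give an O-borylated cyclohexadienyl cation with positive charge on the two carbons flanking the spiro carbon; the oxolane CH2 (future C4) then shifts 1,2 from the spiro carbon (future C8a) to the unsubstituted neighbour (future C4a), leaving an oxocarbenium ion stabilised by O1, and loss of the proton from C4a aromatises the ring to the chroman-6-ol. The closest known reaction type is the dienone–phenol rearrangement, in its para-quinol ether to hydroquinone mono-ether form with ring expansion of a spiro-fused ring. The six-membered dihydropyran ring is not closed by a cyclisation but arises from the five-membered oxolane through this suprafacial 1,2-alkyl shift, which places C4a between C4 and C8a. No new stereocentre is formed: the C2–O1 and C2–C3 bonds stay intact, so the (R) centre from step 1 is carried through and both spiro epimers of 10 converge on one product. The step needs carbon and not oxygen to migrate, which the lone pair of O1 secures because only the carbon shift leaves an oxygen-stabilised cation, and it needs migration to the CH terminus and not the C-methyl terminus, which is secured because only the CH terminus can lose a proton and a shift to the hindered methyl-bearing carbon is reversible. It also needs the three isolated trisubstituted alkenes and the tertiary C2–O1 bond to stay untouched, for which the catalytic Lewis acid, the low temperature and the amine quench are chosen, the dienone oxygen being far more basic than either.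

Step 9
Reactants: 11 (R)-δ-tocotrienol
Product: 13 (2R)-6-hydroxy-2,8-dimethyl-2-[(3E,7E)-4,8,12-trimethyltrideca-3,7,11-trien-1-yl]-3,4-dihydro-2H-chromene-5-carbaldehyde, via 5-(hydroxymethyl)-δ-tocotrienol 12 (not isolated)
Conditions: MgCl2, Et3N, paraformaldehyde, THF, reflux; aq. citric acid work-up
Reagents that add atoms: paraformaldehyde (reacts as formaldehyde), C=O
Why: In the Casnati–Skattebøl ortho-formylation the chloromagnesium phenoxide ArOMgCl delivers formaldehyde to an ortho carbon and a second formaldehyde oxidises the hydroxymethyl intermediate by hydride transfer; C5 should be preferred over C7 because the annulated dihydropyran ring makes C5 the more nucleophilic ortho position of δ-type chromanols (Mills–Nixon effect), and the non-acidic medium spares the polyene.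

**Compound list**

1 | (2E,6E,10E)-3,7,11,15-tetramethylhexadeca-2,6,10,14-tetraen-1-ol (geranylgeraniol) | CC(C)=CCC/C(C)=C/CC/C(C)=C/CC/C(C)=C/CO | starting material
2 | [(2R,3R)-3-methyl-3-[(3E,7E)-4,8,12-trimethyltrideca-3,7,11-trien-1-yl]oxiran-2-yl]methanol | CC(C)=CCC/C(C)=C/CC/C(C)=C/CC[C@@]1(C)O[C@@H]1CO | intermediate
3 | (2S,3R)-2-(iodomethyl)-3-methyl-3-[(3E,7E)-4,8,12-trimethyltrideca-3,7,11-trien-1-yl]oxirane | CC(C)=CCC/C(C)=C/CC/C(C)=C/CC[C@@]1(C)O[C@@H]1CI | intermediate
4 | (3R,6E,10E)-3,7,11,15-tetramethylhexadeca-1,6,10,14-tetraen-3-ol ((R)-geranyllinalool) | CC(C)=CCC/C(C)=C/CC/C(C)=C/CC[C@@](C)(O)C=C | intermediate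
5 | 4-bromo-3-methylphenol | Cc1cc(O)ccc1Br | starting material
6 | tert-butyl(4-bromo-3-methylphenoxy)dimethylsilane | Cc1cc(O[Si](C)(C)C(C)(C)C)ccc1Br | intermediate
7 | (3S,6E,10E)-1-(9-borabicyclo[3.3.1]nonan-9-yl)-3,7,11,15-tetramethylhexadeca-6,10,14-trien-3-ol (same spatial arrangement as 4; descriptor changed by CIP priority) | CC(C)=CCC/C(C)=C/CC/C(C)=C/CC[C@@](C)(O)CCB1C2CCCC1CCC2 | intermediate
8 | (3R,6E,10E)-1-[4-(tert-butyldimethylsilyloxy)-2-methylphenyl]-3,7,11,15-tetramethylhexadeca-6,10,14-trien-3-ol | CC(C)=CCC/C(C)=C/CC/C(C)=C/CC[C@@](C)(O)CCc1ccc(O[Si](C)(C)C(C)(C)C)cc1C | intermediate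
9 | 4-[(3R,6E,10E)-3-hydroxy-3,7,11,15-tetramethylhexadeca-6,10,14-trien-1-yl]-3-methylphenol | CC(C)=CCC/C(C)=C/CC/C(C)=C/CC[C@@](C)(O)CCc1ccc(O)cc1C | intermediate
10 | (2R)-2,6-dimethyl-2-[(3E,7E)-4,8,12-trimethyltrideca-3,7,11-trien-1-yl]-1-oxaspiro[4.5]deca-6,9-dien-8-one (spiro epimers) | CC(C)=CCC/C(C)=C/CC/C(C)=C/CC[C@]1(C)CCC2(O1)C=CC(=O)C=C2C | intermediate
11 | (2R)-2,8-dimethyl-2-[(3E,7E)-4,8,12-trimethyltrideca-3,7,11-trien-1-yl]-3,4-dihydro-2H-chromen-6-ol ((R)-δ-tocotrienol) | CC(C)=CCC/C(C)=C/CC/C(C)=C/CC[C@]1(C)CCc2cc(O)cc(C)c2O1 | intermediate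
12 | (2R)-5-(hydroxymethyl)-2,8-dimethyl-2-[(3E,7E)-4,8,12-trimethyltrideca-3,7,11-trien-1-yl]-3,4-dihydro-2H-chromen-6-ol | CC(C)=CCC/C(C)=C/CC/C(C)=C/CC[C@]1(C)CCc2c(CO)c(O)cc(C)c2O1 | intermediate
13 | (2R)-6-hydroxy-2,8-dimethyl-2-[(3E,7E)-4,8,12-trimethyltrideca-3,7,11-trien-1-yl]-3,4-dihydro-2H-chromene-5-carbaldehyde | CC(C)=CCC/C(C)=C/CC/C(C)=C/CC[C@]1(C)CCc2c(C=O)c(O)cc(C)c2O1 | target

**Step count and risks**

Total steps: 9. Longest linear sequence: 8 steps (steps 1–3 and 5–9, from geranylgeraniol); step 4 is a one-step side branch.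

Steps most likely to fail:

1. Step 8. The proton released on aromatisation may protonate the trisubstituted alkenes and start cation–olefin cyclisation of the side chain. The Lewis acid may also ionise the tertiary C2–O1 bond (erosion of configuration), or the shift may go to the methyl-bearing terminus and be followed by methyl migration. The fallback makes the aryl–O1 bond by palladium catalysis, with no acid and no shift; it sets out from 4 (through alkylborane 7) and returns at 11. Commercial 3-bromo-5-methylphenol is brominated para to the hydroxyl (NBS, MeCN, 0 °C) to 3,4-dibromo-5-methylphenol F1 and silylated (TIPSCl, imidazole, DMF) to (3,4-dibromo-5-methylphenoxy)triisopropylsilane F2. Alkylborane 7, made from 4 as in step 5, should couple at C3–Br of F2, which is the less hindered bromide and, being meta to the silyloxy group, the less electron-rich one (Pd(dppf)Cl2, K3PO4, THF/DMF/H2O, 50 °C). This should give (3R,6E,10E)-1-[2-bromo-3-methyl-5-(triisopropylsilyloxy)phenyl]-3,7,11,15-tetramethylhexadeca-6,10,14-trien-3-ol F3. Intramolecular palladium-catalysed aryl etherification of the tertiary alcohol (Pd(OAc)2, 2-(di-tert-butylphosphino)-1,1'-binaphthyl, Cs2CO3, toluene, 80 °C; Buchwald–Hartwig-type C–O coupling) should then close the six-membered ring at the aryl–oxygen bond with the carbinol C–O bond untouched, giving O-triisopropylsilyl-(R)-δ-tocotrienol F4. Bu4NF in THF then gives 11.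

2. Step 9. The two ortho positions C5 and C7 may not be discriminated well enough, or a second formylation may occur. The fallback introduces the formyl group before the ring system exists, where sterics decide the site; it sets out from 9 and returns at 13. Formylation of 9 under the same MgCl2/Et3N/paraformaldehyde conditions should occur only at the open ortho position para to the methyl group, the other ortho carbon being flanked by OH and CH3. This gives 2-hydroxy-5-[(3R,6E,10E)-3-hydroxy-3,7,11,15-tetramethylhexadeca-6,10,14-trien-1-yl]-4-methylbenzaldehyde F5. Oxidative spirocyclisation with PhI(OAc)2 (CF3CH2OH/CH2Cl2, 0 °C) should give (2R)-2,10-dimethyl-8-oxo-2-[(3E,7E)-4,8,12-trimethyltrideca-3,7,11-trien-1-yl]-1-oxaspiro[4.5]deca-6,9-diene-7-carbaldehyde F6. Catalytic BF3·OEt2 (CH2Cl2, low temperature) should then trigger the same 1,2-shift, now towards a terminus activated by both carbonyl groups, and give 13 directly.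

3. Step 5. Oxidative addition into the electron-rich, ortho-substituted aryl bromide may be slow, so that protodeboronation of the alkylborane or hydroboration of trisubstituted alkenes by excess borane takes over; the aqueous base may also cleave the aryl silyl ether early. The fallback joins the fragments by a Heck reaction and removes the extra unsaturation afterwards; it sets out from 4 and 6 and returns at 8. Heck coupling (Pd(OAc)2, P(o-tol)3, Et3N, DMF, 100 °C) should give (1E,3R,6E,10E)-1-[4-(tert-butyldimethylsilyloxy)-2-methylphenyl]-3,7,11,15-tetramethylhexadeca-1,6,10,14-tetraen-3-ol F7, β-hydride elimination being possible only towards the benzylic carbon because C3 is quaternary. Diimide (2-nitrobenzenesulfonyl hydrazide, Et3N, CH2Cl2, rt) should then reduce the disubstituted styrene-type alkene in preference to the trisubstituted ones and give 8.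

**Further compounds**

F1 | step 8 | 3,4-dibromo-5-methylphenol | Cc1cc(O)cc(Br)c1Br
F2 | step 8 | (3,4-dibromo-5-methylphenoxy)triisopropylsilane | Cc1cc(O[Si](C(C)C)(C(C)C)C(C)C)cc(Br)c1Br
F3 | step 8 | (3R,6E,10E)-1-[2-bromo-3-methyl-5-(triisopropylsilyloxy)phenyl]-3,7,11,15-tetramethylhexadeca-6,10,14-trien-3-ol | CC(C)=CCC/C(C)=C/CC/C(C)=C/CC[C@@](C)(O)CCc1cc(O[Si](C(C)C)(C(C)C)C(C)C)cc(C)c1Br
F4 | step 8 | triisopropyl{[(2R)-2,8-dimethyl-2-[(3E,7E)-4,8,12-trimethyltrideca-3,7,11-trien-1-yl]-3,4-dihydro-2H-chromen-6-yl]oxy}silane | CC(C)=CCC/C(C)=C/CC/C(C)=C/CC[C@]1(C)CCc2cc(O[Si](C(C)C)(C(C)C)C(C)C)cc(C)c2O1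
F5 | step 9 | 2-hydroxy-5-[(3R,6E,10E)-3-hydroxy-3,7,11,15-tetramethylhexadeca-6,10,14-trien-1-yl]-4-methylbenzaldehyde | CC(C)=CCC/C(C)=C/CC/C(C)=C/CC[C@@](C)(O)CCc1cc(C=O)c(O)cc1C
F6 | step 9 | (2R)-2,10-dimethyl-8-oxo-2-[(3E,7E)-4,8,12-trimethyltrideca-3,7,11-trien-1-yl]-1-oxaspiro[4.5]deca-6,9-diene-7-carbaldehyde | CC(C)=CCC/C(C)=C/CC/C(C)=C/CC[C@]1(C)CCC2(O1)C=C(C=O)C(=O)C=C2C
F7 | step 5 | (1E,3R,6E,10E)-1-[4-(tert-butyldimethylsilyloxy)-2-methylphenyl]-3,7,11,15-tetramethylhexadeca-1,6,10,14-tetraen-3-ol | CC(C)=CCC/C(C)=C/CC/C(C)=C/CC[C@@](C)(O)/C=C/c1ccc(O[Si](C)(C)C(C)(C)C)cc1C
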